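The β-ring (carotenoid numbering) is built from an open chain and closed at C2–C3: a neopentyl iodide is turned into a C2 alkylchromium that adds to the C3 aldehyde in a 6-exo Barbier-type cyclisation. The step exploits the quaternary C1 (gem-dimethyl), which leaves C2 without β-hydrogens, and the 1,4-relation of the C3 carbinol to C6, carried as a ketone. A temporary C5 methyl stereocentre, erased when the ring C5=C6 alkene is made, sets C3 as R. The precursor is (3S)-6-iodo-3,5,5-trimethyl-4-oxohexanal. The ring ketone is then elaborated through its enol triflate to a C7–C9 ketophosphonate, which a Horner–Wadsworth–Emmons reaction joins at C9=C10 to a C27 ε-apo-aldehyde made from (R)-α-ionone.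

Key step: step 6

Assumption and convention: (R)-α-ionone is taken as purchasable in enantioenriched (natural-grade) form; atoms are labelled by carotenoid numbering (β-ring C1–C6, chain C7–C15, C19 = the CH2OH carbon on C9, primed numbers for the ε half).

Step 1
Reactants: 1 methyl 3-hydroxy-2,2-dimethylpropanoate
Product: 2 methyl 3-iodo-2,2-dimethylpropanoate
Conditions: I2, PPh3, imidazole, toluene, 90 °C
Reagents that add atoms: iodine ([I][I])
Why: Appel iodination; iodide displaces the alkoxyphosphonium group, and the neopentyl carbon needs heat but can neither eliminate nor rearrange.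

Step 2
Reactants: 2 methyl 3-iodo-2,2-dimethylpropanoate
Product: 4 1-iodo-2,2-dimethylpentan-3-one, via Weinreb amide 3 (not isolated)
Conditions: MeNHOMe·HCl, i-PrMgCl, THF, −20 to 0 °C; then EtMgBr, 0 °C to rt; aq. NH4Cl
Reagents that add atoms: N,O-dimethylhydroxylamine hydrochloride (CNOC.Cl); ethylmagnesium bromide (CC[Mg]Br)
Why: One-pot Weinreb ketone synthesis: the chloromagnesium amide made from the amine salt and i-PrMgCl converts the ester into 3, whose chelated adduct with EtMgBr holds until work-up, when it releases ketone 4 and the amine; the neopentyl iodide is inert to Grignard reagents at this temperature.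

Step 3
Reactants: 4 1-iodo-2,2-dimethylpentan-3-one
Product: 5 (2S)-N-[(3E)-1-iodo-2,2-dimethylpentan-3-ylidene]-2-(methoxymethyl)pyrrolidin-1-amine
Conditions: SAMP [(S)-1-amino-2-(methoxymethyl)pyrrolidine], cat. p-TsOH, cyclohexane, reflux (water separator)
Reagents that add atoms: (S)-1-amino-2-(methoxymethyl)pyrrolidine (COC[C@@H]1CCCN1N)
Why: Acid-catalysed hydrazone condensation with the Enders auxiliary; the amino nitrogen settles anti to the bulky tert-alkyl group and syn to the ethyl group, which is the only side that carries α-hydrogens.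

Step 4
Reactants: 5 SAMP hydrazone of 4
Product: 6 (2S)-N-[(3E,4S)-1-iodo-2,2,4-trimethylhept-6-en-3-ylidene]-2-(methoxymethyl)pyrrolidin-1-amine
Conditions: LiN(i-Pr)2, THF, 0 °C; then allyl bromide, −100 °C to rt
Reagents that add atoms: allyl bromide (C=CCBr)
Why: Enders SAMP-hydrazone alkylation; the chelated lithium azaenolate (amino nitrogen syn to the deprotonated carbon, methyl anti to nitrogen) is allylated on the face away from the methoxymethyl arm, which in the usual SAMP sense should set the new centre (C5) as S, and the iodide has no β-hydrogen and is too hindered to alkylate.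

Step 5
Reactants: 6 allylated SAMP hydrazone
Product: 7 (3S)-6-iodo-3,5,5-trimethyl-4-oxohexanal
Conditions: O3, CH2Cl2, −78 °C; then Me2S
Reagents that add atoms: ozone ([O-][O+]=O)
Why: Ozonolysis cleaves the terminal alkene to the aldehyde and the hydrazone to the ketone in one operation, without epimerising the α-stereocentre under the reductive work-up.

Step 6
Reactants: 7 (3S)-6-iodo-3,5,5-trimethyl-4-oxohexanal
Product: 9 (4R,6S)-4-hydroxy-2,2,6-trimethylcyclohexan-1-one, via alkylchromium dichloride 8 (not isolated)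
Conditions: CrCl2 (5 equiv), cobalt phthalocyanine Co(C32H16N8) (5 mol %), DMF, 25 °C; then water
Reagents that add atoms: none
Why: Cobalt phthalocyanine relays an electron from divalent chromium to the C–I bond, and the neopentyl C2 radical is captured by a second divalent chromium to give 8 (trivalent chromium), which has no β-hydrogen because C1 is quaternary and adds to the C3 aldehyde. The closest known reaction type is the cobalt-catalysed Barbier-type addition of alkylchromium reagents to aldehydes (Nozaki–Hiyama–Kishi family), which is selective for aldehydes over ketones. The six-membered ring closes in a 6-exo-trig mode through a chair-like transition state, helped by the gem-dimethyl group. The new stereocentre C3 (C4 of the cyclohexanone) is controlled by the C5 methyl stereocentre: the C5 methyl must sit equatorial to avoid a syn-diaxial clash with the axial C1 methyl, the C3–O bond is equatorial for the same reason, so oxygen and methyl come out cis and (5S) should give (3R). The step needs chemoselectivity for the aldehyde over the hindered C6 ketone (the C2 radical must be trapped by chromium before a 1,2-acyl shift, hence the high CrCl2 concentration) and facial selectivity from the C1 and C5 substituents; any trans isomer is a separable diastereomer.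

Step 7
Reactants: 9 (4R,6S)-4-hydroxy-2,2,6-trimethylcyclohexan-1-one
Product: 10 (4R,6S)-4-[(tert-butyldimethylsilyl)oxy]-2,2,6-trimethylcyclohexan-1-one
Conditions: TBSCl, imidazole, DMF, rt
Reagents that add atoms: tert-butyldimethylsilyl chloride (CC(C)(C)[Si](C)(C)Cl)
Why: Silyl ether formation at the unhindered secondary alcohol.

Step 8
Reactants: 10 silyl-protected hydroxy ketone
Product: 11 (4R)-4-[(tert-butyldimethylsilyl)oxy]-2,6,6-trimethylcyclohex-1-en-1-yl trifluoromethanesulfonate
Conditions: LiN(i-Pr)2, THF, −78 to 0 °C; then PhNTf2, −78 °C to rt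
Reagents that add atoms: N-phenylbis(trifluoromethanesulfonimide) (O=S(=O)(N(c1ccccc1)S(=O)(=O)C(F)(F)F)C(F)(F)F)
Why: Enol triflate formation; only C5 carries an α-hydrogen, so enolisation is regiospecific, the temporary C5 stereocentre is erased and the ring C5=C6 double bond is in place.

Step 9
Reactants: 11 alkenyl triflate
Product: 12 ethyl 2-[(4R)-4-[(tert-butyldimethylsilyl)oxy]-2,6,6-trimethylcyclohex-1-en-1-yl]acetate
Conditions: BrZnCH2CO2Et, Pd2(dba)3 (2.5 mol %), XPhos (10 mol %), THF, 65 °C
Reagents that add atoms: (2-ethoxy-2-oxoethyl)zinc bromide (CCOC(=O)C[Zn]Br)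
Why: Negishi-type cross-coupling of the alkenyl triflate with a Reformatsky zinc enolate on zerovalent palladium gives the β,γ-unsaturated ester (C7, C8) directly; the bulky biaryl phosphine supports reductive elimination at the tetrasubstituted alkenyl carbon.

Step 10
Reactants: 13 diethyl (2-hydroxyethyl)phosphonate
Product: 14 diethyl [2-[(tert-butyldimethylsilyl)oxy]ethyl]phosphonate
Conditions: TBSCl, imidazole, CH2Cl2, rt
Reagents that add atoms: tert-butyldimethylsilyl chloride (CC(C)(C)[Si](C)(C)Cl)
Why: Silyl ether formation at the primary alcohol that becomes the C19 hydroxyl.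

Step 11
Reactants: 12 ring ester; 14 silyloxyethyl phosphonate
Product: 15 diethyl [1-[(tert-butyldimethylsilyl)oxy]-4-[(4R)-4-[(tert-butyldimethylsilyl)oxy]-2,6,6-trimethylcyclohex-1-en-1-yl]-3-oxobutan-2-yl]phosphonate (both epimers at the phosphorus-bearing carbon)
Conditions: 14 (2.2 equiv), LiN(i-Pr)2 (2.2 equiv), THF, −78 °C; then 12, −78 to −30 °C; aq. NH4Cl
Reagents that add atoms: none
Why: Claisen-type acylation of the α-lithiated phosphonate by the ester gives the β-ketophosphonate (C8–C9 bond); the acidic product consumes the second equivalent of base, and the low temperature holds back β-elimination of silanolate.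

Step 12
Reactants: 16 (R)-α-ionone
Product: 17 (3E)-4-[(1R,4R)-4-hydroxy-2,6,6-trimethylcyclohex-2-en-1-yl]but-3-en-2-one [(3R,6R)-3-hydroxy-α-ionone]
Conditions: cytochrome P450 monooxygenase (CYP102A1 variant, E. coli whole cells), air, D-glucose and glucose dehydrogenase for NADPH recycling, phosphate buffer pH 7.5, 2% DMSO, 25 °C
Reagents that add atoms: dioxygen (O=O)
Why: Enzymatic allylic C–H hydroxylation by a P450 monooxygenase, a transformation known for α-ionone with this enzyme class; oxygen is delivered to the ring allylic methylene trans to the side chain, which should give the (3R,6R)-alcohol without touching the enone.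

Step 13
Reactants: 17 (3R,6R)-3-hydroxy-α-ionone
Product: 18 (1R,4R)-4-[(1E)-3-hydroxy-3-methylpenta-1,4-dien-1-yl]-3,5,5-trimethylcyclohex-2-en-1-ol (both epimers at the tertiary carbinol)
Conditions: CH2=CHMgBr (3 equiv), THF, −20 to 0 °C; then water
Reagents that add atoms: vinylmagnesium bromide (C=C[Mg]Br)
Why: 1,2-Addition of the vinyl Grignard reagent to the methyl ketone (one equivalent is consumed by the hydroxyl group); the new carbinol centre is lost in the next step.

Step 14
Reactants: 18 vinyl carbinol
Product: 19 [(2E,4E)-5-[(1R,4R)-4-hydroxy-2,6,6-trimethylcyclohex-2-en-1-yl]-3-methylpenta-2,4-dien-1-yl]triphenylphosphonium bromide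
Conditions: PPh3·HBr, MeOH/CH2Cl2, 0 °C to rt
Reagents that add atoms: triphenylphosphine hydrobromide ([Br-].c1ccc(cc1)[PH+](c1ccccc1)c1ccccc1)
Why: Acid-induced ionisation of the tertiary bis-allylic alcohol and capture of the pentadienyl cation at its terminus by PPh3 (allylic transposition) should give the C15 phosphonium salt; the secondary ring alcohol ionises far more slowly.

Step 15
Reactants: 19 C15 phosphonium bromide; 20 (2E,4E,6E)-2,7-dimethylocta-2,4,6-trienedial
Product: 21 (2E,4E,6E,8E,10E,12E)-13-[(1R,4R)-4-hydroxy-2,6,6-trimethylcyclohex-2-en-1-yl]-2,7,11-trimethyltrideca-2,4,6,8,10,12-hexaenal (C25 aldehyde)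
Conditions: 20 (2.5 equiv), NaOMe, CH2Cl2/MeOH, 0 °C to rt; then heating in heptane
Reagents that add atoms: none
Why: Wittig olefination of one aldehyde group of the excess symmetrical dialdehyde; the semi-stabilised ylide gives an E/Z mixture at the new double bond that is equilibrated thermally towards the all-E isomer.

Step 16
Reactants: 21 C25 aldehyde
Product: 23 (2E,4E,6E,8E,10E,12E,14E)-15-[(1R,4R)-4-hydroxy-2,6,6-trimethylcyclohex-2-en-1-yl]-4,9,13-trimethylpentadeca-2,4,6,8,10,12,14-heptaenal (C27 aldehyde), via N-cyclohexyl aldimine 22 (not isolated)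
Conditions: diethyl [2-(cyclohexylamino)ethenyl]phosphonate, NaH, THF, 0 °C to rt; then aq. oxalic acid, rt
Reagents that add atoms: diethyl [(E)-2-(cyclohexylamino)ethenyl]phosphonate (CCOP(=O)(OCC)/C=C/NC1CCCCC1); water (O)
Why: Horner–Wadsworth–Emmons formyl-olefination with an enamine phosphonate (a masked formylmethyl anion) and mild hydrolysis of 22 add C10 and C11 as an (E)-enal without over-homologation.

Step 17
Reactants: 15 β-ketophosphonate; 23 C27 aldehyde
Product: 24 3,19-bis-O-(tert-butyldimethylsilyl)siphonaxanthin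
Conditions: LiCl, DBU, MeCN/THF, 0 °C to rt
Reagents that add atoms: none
Why: Horner–Wadsworth–Emmons olefination under mild LiCl/amine conditions forms C9=C10; the α-substituted β-ketophosphonate should give the trisubstituted enone with the acyl group trans to the polyene, and the doubly activated C9–H is far more acidic than the C7 methylene.

Step 18
Reactants: 24 bis-silyl ether
Product: 25 (3R,3'R,6'R)-siphonaxanthin (3,3',19-trihydroxy-7,8-dihydro-β,ε-caroten-8-one)
Conditions: Bu4NF, AcOH, THF, 0 °C to rt
Reagents that add atoms: none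
Why: Fluoride-mediated desilylation buffered with acetic acid should free both hydroxyls without conjugating the β,γ-unsaturated ketone or ionising the allylic ε-ring alcohol.

Compound list
1 | methyl 3-hydroxy-2,2-dimethylpropanoate | COC(=O)C(C)(C)CO | starting material
2 | methyl 3-iodo-2,2-dimethylpropanoate | COC(=O)C(C)(C)CI | intermediate
3 | 3-iodo-N-methoxy-N,2,2-trimethylpropanamide | CON(C)C(=O)C(C)(C)CI | intermediate
4 | 1-iodo-2,2-dimethylpentan-3-one | CCC(=O)C(C)(C)CI | intermediate
5 | (2S)-N-[(3E)-1-iodo-2,2-dimethylpentan-3-ylidene]-2-(methoxymethyl)pyrrolidin-1-amine | CC/C(=N\N1CCC[C@H]1COC)C(C)(C)CI | intermediate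
6 | (2S)-N-[(3E,4S)-1-iodo-2,2,4-trimethylhept-6-en-3-ylidene]-2-(methoxymethyl)pyrrolidin-1-amine | C=CC[C@H](C)/C(=N\N1CCC[C@H]1COC)C(C)(C)CI | intermediate
7 | (3S)-6-iodo-3,5,5-trimethyl-4-oxohexanal | O=CC[C@H](C)C(=O)C(C)(C)CI | intermediate
8 | dichloro[(4S)-2,2,4-trimethyl-3,6-dioxohexyl]chromium | O=CC[C@H](C)C(=O)C(C)(C)C[Cr](Cl)Cl | intermediate
9 | (4R,6S)-4-hydroxy-2,2,6-trimethylcyclohexan-1-one | O=C1[C@@H](C)C[C@@H](O)CC1(C)C | intermediate
10 | (4R,6S)-4-[(tert-butyldimethylsilyl)oxy]-2,2,6-trimethylcyclohexan-1-one | O=C1[C@@H](C)C[C@@H](O[Si](C)(C)C(C)(C)C)CC1(C)C | intermediate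
11 | (4R)-4-[(tert-butyldimethylsilyl)oxy]-2,6,6-trimethylcyclohex-1-en-1-yl trifluoromethanesulfonate | FC(F)(F)S(=O)(=O)OC1=C(C)C[C@@H](O[Si](C)(C)C(C)(C)C)CC1(C)C | intermediate
12 | ethyl 2-[(4R)-4-[(tert-butyldimethylsilyl)oxy]-2,6,6-trimethylcyclohex-1-en-1-yl]acetate | CCOC(=O)CC1=C(C)C[C@@H](O[Si](C)(C)C(C)(C)C)CC1(C)C | intermediate
13 | diethyl (2-hydroxyethyl)phosphonate | CCOP(=O)(CCO)OCC | starting material
14 | diethyl [2-[(tert-butyldimethylsilyl)oxy]ethyl]phosphonate | CCOP(=O)(CCO[Si](C)(C)C(C)(C)C)OCC | intermediate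
15 | diethyl [1-[(tert-butyldimethylsilyl)oxy]-4-[(4R)-4-[(tert-butyldimethylsilyl)oxy]-2,6,6-trimethylcyclohex-1-en-1-yl]-3-oxobutan-2-yl]phosphonate | CCOP(=O)(OCC)C(CO[Si](C)(C)C(C)(C)C)C(=O)CC1=C(C)C[C@@H](O[Si](C)(C)C(C)(C)C)CC1(C)C | intermediate
16 | (3E)-4-[(1R)-2,6,6-trimethylcyclohex-2-en-1-yl]but-3-en-2-one, (R)-α-ionone | CC1=CCCC(C)(C)[C@H]1/C=C/C(C)=O | starting material
17 | (3E)-4-[(1R,4R)-4-hydroxy-2,6,6-trimethylcyclohex-2-en-1-yl]but-3-en-2-one | CC1=C[C@H](O)CC(C)(C)[C@H]1/C=C/C(C)=O | intermediate
18 | (1R,4R)-4-[(1E)-3-hydroxy-3-methylpenta-1,4-dien-1-yl]-3,5,5-trimethylcyclohex-2-en-1-ol | CC1=C[C@H](O)CC(C)(C)[C@H]1/C=C/C(C)(O)C=C | intermediate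
19 | [(2E,4E)-5-[(1R,4R)-4-hydroxy-2,6,6-trimethylcyclohex-2-en-1-yl]-3-methylpenta-2,4-dien-1-yl]triphenylphosphonium bromide | CC1=C[C@H](O)CC(C)(C)[C@H]1/C=C/C(C)=C/C[P+](c1ccccc1)(c1ccccc1)c1ccccc1.[Br-] | intermediate
20 | (2E,4E,6E)-2,7-dimethylocta-2,4,6-trienedial | O=C/C(C)=C/C=C/C=C(C)/C=O | starting material
21 | (2E,4E,6E,8E,10E,12E)-13-[(1R,4R)-4-hydroxy-2,6,6-trimethylcyclohex-2-en-1-yl]-2,7,11-trimethyltrideca-2,4,6,8,10,12-hexaenal | CC1=C[C@H](O)CC(C)(C)[C@H]1/C=C/C(C)=C/C=C/C(C)=C/C=C/C=C(C)/C=O | intermediate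
22 | N-cyclohexyl imine of aldehyde 23 | CC1=C[C@H](O)CC(C)(C)[C@H]1/C=C/C(C)=C/C=C/C(C)=C/C=C/C=C(C)/C=C/C=NC1CCCCC1 | intermediate
23 | (2E,4E,6E,8E,10E,12E,14E)-15-[(1R,4R)-4-hydroxy-2,6,6-trimethylcyclohex-2-en-1-yl]-4,9,13-trimethylpentadeca-2,4,6,8,10,12,14-heptaenal | CC1=C[C@H](O)CC(C)(C)[C@H]1/C=C/C(C)=C/C=C/C(C)=C/C=C/C=C(C)/C=C/C=O | intermediate
24 | 3,19-bis-O-(tert-butyldimethylsilyl)siphonaxanthin | CC1=C[C@H](O)CC(C)(C)[C@H]1/C=C/C(C)=C/C=C/C(C)=C/C=C/C=C(C)/C=C/C=C(\CO[Si](C)(C)C(C)(C)C)C(=O)CC1=C(C)C[C@@H](O[Si](C)(C)C(C)(C)C)CC1(C)C | intermediate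
25 | (3R,3'R,6'R)-siphonaxanthin | CC1=C[C@H](O)CC(C)(C)[C@H]1/C=C/C(C)=C/C=C/C(C)=C/C=C/C=C(C)/C=C/C=C(\CO)C(=O)CC1=C(C)C[C@@H](O)CC1(C)C | target

Total step count: 18. Longest linear sequence: 12 steps (steps 1–9, 11, 17 and 18).

Steps most likely to fail

Step 6. The addition to the aldehyde may proceed with poor facial discrimination, so that the carbinol centre is formed as a mixture of epimers (made worse if part of the C2 radical or alkylchromium is drawn towards the neighbouring C6 carbonyl). The fallback sets out from keto aldehyde 7 and comes back to 9; the carbinol configuration is then corrected by invertive substitution instead of being trusted to the C–C bond formation. The cyclisation is run as in step 6 and the epimers are separated. The trans epimer (4S,6S)-4-hydroxy-2,2,6-trimethylcyclohexan-1-one F1 is subjected to a Mitsunobu reaction (4-nitrobenzoic acid, PPh3, DIAD, THF, 0 °C to rt). Its axial C–O bond should be displaced from the open equatorial side with inversion to give (1R,5S)-3,3,5-trimethyl-4-oxocyclohexyl 4-nitrobenzoate F2. Methanolysis with K2CO3 in MeOH at 0 °C then frees 9; the centre next to the hindered ketone is not at risk under these conditions and is erased in step 8 in any case.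

Step 9. Transmetalation and reductive elimination at the hindered, tetrasubstituted alkenylpalladium may be too slow, so that protodetriflation and decomposition of the zinc enolate take over. The fallback sets out from ketone 10 and comes back to ester 12, building the C6–C7 bond by carbonyl addition instead of cross-coupling. The lithium enolate of ethyl acetate (EtOAc, LiN(i-Pr)2, CeCl3, THF, −78 °C) should add to the hindered carbonyl to give ethyl 2-[(4R,6S)-4-[(tert-butyldimethylsilyl)oxy]-1-hydroxy-2,2,6-trimethylcyclohexyl]acetate F3. Dehydration with SOCl2 and pyridine at 0 °C should give 12 together with the exocyclic conjugated isomer ethyl 2-[(4R)-4-[(tert-butyldimethylsilyl)oxy]-2,2,6-trimethylcyclohexylidene]acetate F4. Catalytic DBU is expected to drain F4 into the less strained endocyclic β,γ-unsaturated ester 12.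

Step 3. Condensation of the hindered tert-alkyl ketone with the hydrazine may stall, and the crowded azaenolate of step 4 may form slowly or in a geometry that erodes the sense of induction. The fallback sets out from ketone 4 and comes back to keto aldehyde 7, replacing the auxiliary by catalytic asymmetric allylation. NaN(SiMe3)2 and allyl chloroformate in THF at −78 °C should give allyl (Z)-(1-iodo-2,2-dimethylpent-3-en-3-yl) carbonate F5. Decarboxylative asymmetric allylic alkylation of Tsuji–Trost type then follows, with Pd2(dba)3 and N,N'-bis[2-(diphenylphosphanyl)benzoyl]cyclohexane-1,2-diamine in toluene at rt, using the ligand enantiomer that delivers the S ketone. It should give (4S)-1-iodo-2,2,4-trimethylhept-6-en-3-one F6. Ozonolysis (O3, CH2Cl2, −78 °C; Me2S) of the terminal alkene then returns 7.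

Further compounds
F1 | step 6 | (4S,6S)-4-hydroxy-2,2,6-trimethylcyclohexan-1-one | O=C1[C@@H](C)C[C@H](O)CC1(C)C
F2 | step 6 | (1R,5S)-3,3,5-trimethyl-4-oxocyclohexyl 4-nitrobenzoate | O=C1[C@@H](C)C[C@@H](OC(=O)c2ccc(cc2)[N+](=O)[O-])CC1(C)C
F3 | step 9 | ethyl 2-[(4R,6S)-4-[(tert-butyldimethylsilyl)oxy]-1-hydroxy-2,2,6-trimethylcyclohexyl]acetate | CCOC(=O)CC1(O)[C@@H](C)C[C@@H](O[Si](C)(C)C(C)(C)C)CC1(C)C
F4 | step 9 | ethyl 2-[(4R)-4-[(tert-butyldimethylsilyl)oxy]-2,2,6-trimethylcyclohexylidene]acetate | CCOC(=O)C=C1C(C)C[C@@H](O[Si](C)(C)C(C)(C)C)CC1(C)C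
F5 | step 3 | allyl (Z)-(1-iodo-2,2-dimethylpent-3-en-3-yl) carbonate | C=CCOC(=O)O/C(=C\C)C(C)(C)CI
F6 | step 3 | (4S)-1-iodo-2,2,4-trimethylhept-6-en-3-one | C=CC[C@H](C)C(=O)C(C)(C)CI
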